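Early on, the delta flask climbs steeply: 8.3% of product by 1.33 min, a slope of 0.0624 min⁻¹.

| flask | starting material | coupling partner | protic impurity | catalyst | remark | time |
|---|---|---|---|---|---|---|
| delta | 0.20 M | 0.30 M | 0.020 M | 1 mM | run made earlier |  |
| zeta | 0.10 M | 0.30 M | 0.020 M | 1 mM | run made earlier |  |
| alpha | 0.15 M | 0.30 M | 0.020 M | 1 mM | run made earlier |  |
| beta | 0.20 M | 0.30 M | 0.030 M | 1 mM | run made earlier |  |
| alder | 0.20 M (in portions, 3, over 6.0 min) | 0.300 M | 0.0200 M | 1.0 mM | first portion at the start, last at 6.0 min | 30 min |
| elm | 0.20 M | 0.300 M (fed, over 6.0 min) | 0.0200 M | 1.0 mM | all else is in the flask from the start; the feed brings no volume worth counting | 30 min |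
| oak | 0.20 M | 0.300 M | 0.0200 M | 1.0 mM | everything together at the start | 30 min |
| cedar | 0.20 M (fed, over 6.0 min) | 0.300 M | 0.0200 M | 1.0 mM | all else is in the flask from the start; the feed brings no volume worth counting | 30 min |

- delta (time / min: product / %): 1.33: 8.3; 2.00: 10.7; 3.00: 13.2; 5.00: 14.8; 8.00: 17.1; 12.0: 18.6; 20.0: 17.8
- zeta (time / min: product / %): 1.50: 8.8; 5.00: 15.5; 8.00: 17.6; 12.0: 18.6; 20.0: 19.3; 25.0: 19.2; 30.0: 19.5
- alpha (time / min: product / %): 1.50: 9.0; 5.00: 15.6; 8.00: 17.1; 12.0: 18.7; 20.0: 18.9; 25.0: 19.0; 30.0: 18.8
- beta (time / min: product / %): 2.50: 11.2; 8.00: 16.5; 15.0: 17.1; 20.0: 17.7; 30.0: 17.9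

(standard deviation of a reading: 0.3 percentage points)

- the best flask by amount of product, in percent of the starting material charged; "all alike" if 1.5 percentage points covers them all (alder / elm / oak / cedar / all alike)
- amount of product at the end, in percent of the starting material charged, alder
- amount of product at the end, in percent of the starting material charged, elm
- amount of product at the end, in percent of the starting material charged, oak
- amount of product at the end, in percent of the starting material charged, cedar



Between 3.00 min and 8.00 min the delta slope is 0.00780 min⁻¹, so the knee lies in the first minutes. The last two delta readings give a level of 18.2%. Zeta, with 0.10 M of starting material, ends at 19.5%, and alpha, with 0.15 M, at 18.8%. So we take the rate as first order in starting material: pseudo-first-order, with a rate constant that dies away.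

What dies? Delta's product needs 0.0364 M of coupling partner, less than the 0.30 M charged, yet the curve stops. We suspect that coupling partner sets the rate and is lost by other paths, with protic impurity taking its share mole for mole.

reach = −ln(share not turned into product at the level) = 0.201

Reach is the first-order exposure that a molecule of starting material has ahead of it, and we take it as proportional to coupling partner minus protic impurity. Beta tests this weakly:

beta level = 17.6%, read 17.9%

A portion of starting material arriving late meets the reach left on the delta curve:

at 3.00 min: 5.76%; at 6.0 min: 3.12%

alder = 9.03%; cedar = 7.39%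

Oak has the delta charges, so we put it at 18.2%. If coupling partner dies first order, feeding it leaves the area under its curve unchanged, so we put elm at 18.2% too. We name oak, as elm rests on that assumption.

The forecast says oak, with alder 9.9%, elm 13%, oak 19% and cedar 8.5%, and on elm, where our figure stands higher, it writes “I guess 13%, very uncertain”.

Oak gives 18.3%, more than elm at 16.2%, alder at 10.6% and cedar at 9.66%.

    starting material + coupling partner + catalyst → catalyst + product (k = 402 L² mol⁻² min⁻¹)
    coupling partner + protic impurity → quenched reagent (k = 8.23 L mol⁻¹ min⁻¹)
    coupling partner → decomposed reagent (k = 0.259 min⁻¹)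
    starting material ⇌ dormant form (K = 1.20, k = 0.857 min⁻¹)

Our elm stood 2 percentage points high. Scaling cedar's reach to a cedar flask with 0.75 M of coupling partner gives 23.3%, and that flask gives 23.0%, more than oak. Oak keeps 0.015% of its coupling partner at 30.0 min, and that share of its reach is worth about 0.0025 points of product. At 300 min oak still stands at 18.4%, with 37.1% of its starting material free and 44.5% as dormant form.

All runs were computed with constants of no real substance; noise was put on by code.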